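The plan builds ring A of unit 1 (the 8-arylflavone) around the future biaryl bond instead of joining two finished arenes. That ring has a 1,3,5-trioxygenated pattern in which no two oxygens are alike: C8a carries the pyranone oxygen O1, C7 a methyl ether, C5 a free hydroxyl, and the aryl group on C8 lies between C8a and C7. A Danheiser benzannulation of 3-ethoxycyclobutenone with an aryl methyl ynol ether, whose arene is ring B of unit 2 with the aldehyde masked as a dioxolane, makes C8–C8a, C6–C7 and C4a–C8a in one operation and puts OH, OMe and OEt on the right carbons. Both pyranones follow by established flavone chemistry.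

Key step: step 4

Assumption: the target SMILES carries no stereodescriptor, so the hindered C8–C2' biaryl axis is left undefined and there is no stereocentre to set.

Labels: unit 1 is the flavone that bears the aryl group at C8 (O1, C2 to C8a; its own ring B is the 4-methoxyphenyl group). Unit 2 is the 5,7-dihydroxyflavone whose ring B (C1' to C6', OMe on C4') is bonded through C2' to C8 of unit 1.

Structure check:
- Ketene part of the cascade: the C=O carbon becomes C8a, the α-carbon C6, C–OEt becomes C5 and the ring CH2 C4a.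
- Alkyne part: the aryl-bearing carbon becomes C8 and the methoxy-bearing carbon C7.
- The alkyne (C13H14O4) and the cyclobutenone (C6H8O2) therefore combine without loss of atoms to a phenol C19H22O6 with the required pattern.
- The bromoaldehyde (CHO para to OMe, Br ortho to CHO) matches ring B of unit 2.
- No structure needs correcting.

Design points:
- (a) A methyl ynol ether has no β-hydrogen, so it cannot fragment on heating, and its methyl group is the C7 methyl ether of the target.
- (b) The dioxolane derives from a p-methoxybenzaldehyde. After the key step it sits next to a free phenol on the neighbouring ring, and any Brønsted or Lewis acid would fold the pair into a cyclic 6H-benzo[c]chromene acetal.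
  - C4a is therefore functionalised under basic conditions (magnesium-mediated formylation in place of a Friedel–Crafts or Fries acetylation).
  - The pyranone is closed with an amine, and acid is admitted only once O1 is locked in the ring.
  - Acid-sensitive intermediates are chromatographed on Et3N-deactivated silica.
- (c) The C5 ethyl ether is peri to C4=O, so it leaves by chelation together with the benzyl groups in one final operation.

Step 1
Reactants: 1 2-bromo-4-methoxybenzaldehyde
Product: 2 2-(2-bromo-4-methoxyphenyl)-1,3-dioxolane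
Conditions: HOCH2CH2OH (3 equiv), p-TsOH·H2O (2 mol %), toluene, reflux, Dean–Stark; aq NaHCO3
Reagents that add atoms: ethylene glycol, OCCO
Why: Acid-catalysed acetalisation with azeotropic removal of water masks the aldehyde against the amide base, the organozinc reagent and the ketenes that follow.

Step 2
Reactants: 2 2-(2-bromo-4-methoxyphenyl)-1,3-dioxolane; 3 chloroacetaldehyde dimethyl acetal
Product: 6 2-[4-methoxy-2-(methoxyethynyl)phenyl]-1,3-dioxolane, via lithium methoxyacetylide 4 (not isolated), via methoxyethynylzinc chloride 5 (not isolated)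
Conditions: Et2NH, n-BuLi (4.5 equiv each), THF, 0 °C; 3 (1.5 equiv), 0 °C; ZnCl2 (3 equiv), 0 °C to rt; 2, Pd(OAc)2 (3 mol %), SPhos (6 mol %), 50 °C; aq NaHCO3; Et3N-deactivated SiO2
Reagents that add atoms: none
Why: Double elimination of the chloroacetal with three equivalents of lithium amide gives the lithium alkoxyacetylide, transmetalation to zinc tempers its basicity, and a Negishi alkynylation on zerovalent palladium carrying an electron-rich biarylphosphine couples it to the ortho-substituted aryl bromide without touching the acetal.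

Step 3
Reactants: 7 ethoxyacetylene; 8 acetone
Product: 10 3-ethoxycyclobut-2-en-1-one, via ketene 9 (not isolated)
Conditions: acetone vapour through a hot-wire ketene generator (ca. 700 °C); gas stream into 7, CH2Cl2, 0 °C to rt; distillation under reduced pressure
Reagents that add atoms: none
Why: In this thermal ketene–alkyne [2+2] cycloaddition the nucleophilic terminal carbon of the alkoxyalkyne bonds to the ketene carbonyl carbon, so the 3-alkoxycyclobutenone should form as a single regioisomer.

Step 4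
Reactants: 6 2-[4-methoxy-2-(methoxyethynyl)phenyl]-1,3-dioxolane; 10 3-ethoxycyclobut-2-en-1-one
Product: 15 2-[2-(1,3-dioxolan-2-yl)-5-methoxyphenyl]-5-ethoxy-3-methoxyphenol, via ethoxyvinylketene 11 (not isolated), via 4-vinylcyclobutenone 12 (not isolated), via dienylketene 13 (not isolated), via cyclohexadienone 14 (not isolated)
Conditions: 10 (1.5 equiv), toluene (0.4 M), BHT (trace), sealed tube, 110 °C then 140 °C; then K2CO3, MeOH, rt; Et3N-deactivated SiO2
Reagents that add atoms: none
Why: Heating opens 10 in a reversible four-electron electrocyclic reaction to vinylketene 11, and the ketene C=C of 11 adds to the electron-rich triple bond of 6 in a [2+2] cycloaddition that forms C8–C8a and C6–C7 and gives 4-vinylcyclobutenone 12. A second four-electron (conrotatory) opening leads to dienylketene 13, and since this opening is reversible the material drains through the isomer with the ethoxyvinyl group cis to the ketene, which closes C4a–C8a by a disrotatory six-electron electrocyclisation, the mode by which the only new ring (the six-membered carbocyclic ring A) is made; dienone 14 then tautomerises to phenol 15. The reaction type is the Danheiser benzannulation of cyclobutenones with alkynyl ethers, with a 3-alkoxycyclobutenone as a less usual partner that, as a stabilised vinylogous ester, should need the upper end of the normal temperature range. The selectivity required is the orientation of the [2+2] step, and it is secured by the polarisation of the ynol ether: oxygen donation makes the aryl-bearing carbon the nucleophile, this carbon bonds to the ketene carbonyl carbon, and the aryl group therefore ends between the new hydroxyl (C8a) and the methoxy group (C7), with ethoxy on C5. No stereocentre is created in 15, the sp3 carbon of 12 being lost on ring opening. The medium is neutral, so the dioxolane and the ynol ether survive, the methyl ynol ether cannot fragment by a retro-ene path, and the K2CO3/MeOH treatment returns any phenol that excess ketene has acylated.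

Step 5
Reactants: 15 2-[2-(1,3-dioxolan-2-yl)-5-methoxyphenyl]-5-ethoxy-3-methoxyphenol
Product: 16 3-[2-(1,3-dioxolan-2-yl)-5-methoxyphenyl]-6-ethoxy-2-hydroxy-4-methoxybenzaldehyde
Conditions: MgCl2 (3 equiv), Et3N (6 equiv), (CH2O)n (10 equiv), MeCN, reflux; aq NH4Cl
Reagents that add atoms: paraformaldehyde (as formaldehyde), C=O
Why: In the Casnati–Skattebøl formylation the magnesium phenoxide delivers bound formaldehyde only to an ortho carbon, of which C4a is the sole free one, a second formaldehyde accepts hydride to give the aldehyde, and the basic medium spares the acid-labile dioxolane.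

Step 6
Reactants: 16 3-[2-(1,3-dioxolan-2-yl)-5-methoxyphenyl]-6-ethoxy-2-hydroxy-4-methoxybenzaldehyde; 17 4-ethynylanisole
Product: 19 2-[2-(1,3-dioxolan-2-yl)-5-methoxyphenyl]-5-ethoxy-6-[1-hydroxy-3-(4-methoxyphenyl)prop-2-yn-1-yl]-3-methoxyphenol (racemic carbinol), via lithium arylacetylide 18 (not isolated)
Conditions: 17 (3 equiv), n-BuLi (2.9 equiv), THF, −78 °C; 16, −78 °C to 0 °C; pH 7 buffer; crude product taken on at once
Reagents that add atoms: none
Why: This is a 1,2-addition of a lithium acetylide to the aldehyde, in which one equivalent deprotonates the phenol so that the dianionic adduct cannot ionise to a quinone methide, and the carbinol centre is formed without control and is erased in step 7.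

Step 7
Reactants: 19 2-[2-(1,3-dioxolan-2-yl)-5-methoxyphenyl]-5-ethoxy-6-[1-hydroxy-3-(4-methoxyphenyl)prop-2-yn-1-yl]-3-methoxyphenol
Product: 20 1-{3-[2-(1,3-dioxolan-2-yl)-5-methoxyphenyl]-6-ethoxy-2-hydroxy-4-methoxyphenyl}-3-(4-methoxyphenyl)prop-2-yn-1-one
Conditions: MnO2 (activated, 15 equiv), CH2Cl2, rt
Reagents that add atoms: none
Why: Activated MnO2 oxidises benzylic-propargylic alcohols selectively under neutral conditions, and the resulting ynone is stabilised by the hydrogen bond from the C8a hydroxyl.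

Step 8
Reactants: 20 1-{3-[2-(1,3-dioxolan-2-yl)-5-methoxyphenyl]-6-ethoxy-2-hydroxy-4-methoxyphenyl}-3-(4-methoxyphenyl)prop-2-yn-1-one
Product: 23 2-[5-ethoxy-7-methoxy-2-(4-methoxyphenyl)-4-oxo-4H-chromen-8-yl]-4-methoxybenzaldehyde, via enaminone 21 (not isolated), via flavone acetal 22 (not isolated)
Conditions: Et2NH (5 equiv), EtOH, 60 °C; evaporate; 1 M aq HCl–THF (1:4), rt
Reagents that add atoms: water, O
Why: Aza-Michael addition of the secondary amine gives push-pull enaminone 21, in which the phenol can attack only the β-carbon, so addition–elimination gives the six-membered pyranone and no aurone, and with O1 now tied into the ring dilute acid hydrolyses the acetal without lactol formation.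

Step 9
Reactants: 24 2,4,6-trihydroxyacetophenone
Product: 25 1-[2,4-bis(benzyloxy)-6-hydroxyphenyl]ethan-1-one
Conditions: BnBr (2.1 equiv), K2CO3 (2.2 equiv), DMF, rt to 40 °C
Reagents that add atoms: benzyl bromide, BrCc1ccccc1
Why: In this Williamson etherification the last ortho hydroxyl is held in a strong hydrogen bond to the ketone and stays free when only two equivalents of benzyl bromide are used.

Step 10
Reactants: 23 2-[5-ethoxy-7-methoxy-2-(4-methoxyphenyl)-4-oxo-4H-chromen-8-yl]-4-methoxybenzaldehyde; 25 1-[2,4-bis(benzyloxy)-6-hydroxyphenyl]ethan-1-one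
Product: 26 (E)-1-[2,4-bis(benzyloxy)-6-hydroxyphenyl]-3-{2-[5-ethoxy-7-methoxy-2-(4-methoxyphenyl)-4-oxo-4H-chromen-8-yl]-4-methoxyphenyl}prop-2-en-1-one
Conditions: KOH (50% aq, 10 equiv), EtOH–THF, rt; dilute HCl to pH 5
Reagents that add atoms: none
Why: Claisen–Schmidt condensation of the non-enolisable aldehyde with the acetophenone enolate, followed by E1cB loss of water, gives the thermodynamically preferred E-enone.

Step 11
Reactants: 26 (E)-1-[2,4-bis(benzyloxy)-6-hydroxyphenyl]-3-{2-[5-ethoxy-7-methoxy-2-(4-methoxyphenyl)-4-oxo-4H-chromen-8-yl]-4-methoxyphenyl}prop-2-en-1-one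
Product: 28 8-{2-[5,7-bis(benzyloxy)-4-oxo-4H-chromen-2-yl]-5-methoxyphenyl}-5-ethoxy-7-methoxy-2-(4-methoxyphenyl)-4H-chromen-4-one, via flavanone 27 (not isolated)
Conditions: I2 (10 mol %), DMSO, 130 °C; aq Na2S2O3
Reagents that add atoms: none
Why: The iodine-catalysed oxidative cyclisation of a 2'-hydroxychalcone in DMSO (oxa-Michael closure to the flavanone, then dehydrogenation with DMSO as terminal oxidant) is the standard flavone synthesis and leaves benzyl, ethyl and methyl ethers in place.

Step 12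
Reactants: 28 8-{2-[5,7-bis(benzyloxy)-4-oxo-4H-chromen-2-yl]-5-methoxyphenyl}-5-ethoxy-7-methoxy-2-(4-methoxyphenyl)-4H-chromen-4-one
Product: 29 8-[2-(5,7-dihydroxy-4-oxo-4H-chromen-2-yl)-5-methoxyphenyl]-5-hydroxy-7-methoxy-2-(4-methoxyphenyl)-4H-chromen-4-one (target, CNP0114008.0)
Conditions: BCl3 (1 M in CH2Cl2, 10 equiv), C6HMe5 (6 equiv), CH2Cl2, −78 °C to rt; 1 M aq HCl–THF, rt
Reagents that add atoms: none
Why: In this Lewis-acid ether cleavage BCl3 removes the benzyl aryl ethers at low temperature with pentamethylbenzene as cation trap and, on warming, the C5 ethyl ether through the six-membered boron chelate with C4=O, whereas the three methyl ethers (C7, the 4-methoxyphenyl group of unit 1, C4' of unit 2) have no such assistance and persist.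

Compound list
1 | 2-bromo-4-methoxybenzaldehyde | COc1ccc(C=O)c(Br)c1 | starting material
2 | 2-(2-bromo-4-methoxyphenyl)-1,3-dioxolane | COc1ccc(C2OCCO2)c(Br)c1 | intermediate
3 | chloroacetaldehyde dimethyl acetal | COC(CCl)OC | starting material
4 | lithium methoxyacetylide | [Li]C#COC | intermediate
5 | (methoxyethynyl)zinc chloride | COC#C[Zn]Cl | intermediate
6 | 2-[4-methoxy-2-(methoxyethynyl)phenyl]-1,3-dioxolane | COC#Cc1cc(OC)ccc1C1OCCO1 | intermediate
7 | ethoxyacetylene | CCOC#C | starting material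
8 | acetone | CC(C)=O | starting material
9 | ketene | C=C=O | intermediate
10 | 3-ethoxycyclobut-2-en-1-one | CCOC1=CC(=O)C1 | intermediate
11 | 3-ethoxybuta-1,3-dien-1-one (ethoxyvinylketene) | C=C(OCC)C=C=O | intermediate
12 | 2-[2-(1,3-dioxolan-2-yl)-5-methoxyphenyl]-4-(1-ethoxyvinyl)-3-methoxycyclobut-2-en-1-one (racemic, transient) | C=C(OCC)C1C(OC)=C(C1=O)c2cc(OC)ccc2C3OCCO3 | intermediate
13 | (3E)-2-[2-(1,3-dioxolan-2-yl)-5-methoxyphenyl]-5-ethoxy-3-methoxyhexa-1,3,5-trien-1-one (dienylketene, ketene and ethoxyvinyl groups cis) | C=C(OCC)/C=C(OC)\C(=C=O)c1cc(OC)ccc1C1OCCO1 | intermediate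
14 | 2-[2-(1,3-dioxolan-2-yl)-5-methoxyphenyl]-5-ethoxy-3-methoxycyclohexa-2,4-dien-1-one | CCOC1=CC(OC)=C(C(=O)C1)c1cc(OC)ccc1C1OCCO1 | intermediate
15 | 2-[2-(1,3-dioxolan-2-yl)-5-methoxyphenyl]-5-ethoxy-3-methoxyphenol | CCOc1cc(O)c(c(OC)c1)-c1cc(OC)ccc1C1OCCO1 | intermediate
16 | 3-[2-(1,3-dioxolan-2-yl)-5-methoxyphenyl]-6-ethoxy-2-hydroxy-4-methoxybenzaldehyde | CCOc1cc(OC)c(-c2cc(OC)ccc2C2OCCO2)c(O)c1C=O | intermediate
17 | 4-ethynylanisole | C#Cc1ccc(OC)cc1 | starting material
18 | lithium (4-methoxyphenyl)acetylide | [Li]C#Cc1ccc(OC)cc1 | intermediate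
19 | 2-[2-(1,3-dioxolan-2-yl)-5-methoxyphenyl]-5-ethoxy-6-[1-hydroxy-3-(4-methoxyphenyl)prop-2-yn-1-yl]-3-methoxyphenol (racemic) | CCOc1cc(OC)c(-c2cc(OC)ccc2C2OCCO2)c(O)c1C(O)C#Cc1ccc(OC)cc1 | intermediate
20 | 1-{3-[2-(1,3-dioxolan-2-yl)-5-methoxyphenyl]-6-ethoxy-2-hydroxy-4-methoxyphenyl}-3-(4-methoxyphenyl)prop-2-yn-1-one | CCOc1cc(OC)c(-c2cc(OC)ccc2C2OCCO2)c(O)c1C(=O)C#Cc1ccc(OC)cc1 | intermediate
21 | 3-(diethylamino)-1-{3-[2-(1,3-dioxolan-2-yl)-5-methoxyphenyl]-6-ethoxy-2-hydroxy-4-methoxyphenyl}-3-(4-methoxyphenyl)prop-2-en-1-one (configurationally mobile push-pull alkene) | CCOc1cc(OC)c(-c2cc(OC)ccc2C2OCCO2)c(O)c1C(=O)C=C(N(CC)CC)c1ccc(OC)cc1 | intermediate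
22 | 8-[2-(1,3-dioxolan-2-yl)-5-methoxyphenyl]-5-ethoxy-7-methoxy-2-(4-methoxyphenyl)-4H-chromen-4-one | CCOc1cc(OC)c(-c2cc(OC)ccc2C2OCCO2)c2oc(-c3ccc(OC)cc3)cc(=O)c12 | intermediate
23 | 2-[5-ethoxy-7-methoxy-2-(4-methoxyphenyl)-4-oxo-4H-chromen-8-yl]-4-methoxybenzaldehyde | CCOc1cc(OC)c(-c2cc(OC)ccc2C=O)c2oc(-c3ccc(OC)cc3)cc(=O)c12 | intermediate
24 | 2,4,6-trihydroxyacetophenone | CC(=O)c1c(O)cc(O)cc1O | starting material
25 | 1-[2,4-bis(benzyloxy)-6-hydroxyphenyl]ethan-1-one | CC(=O)c1c(O)cc(OCc2ccccc2)cc1OCc1ccccc1 | intermediate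
26 | (E)-1-[2,4-bis(benzyloxy)-6-hydroxyphenyl]-3-{2-[5-ethoxy-7-methoxy-2-(4-methoxyphenyl)-4-oxo-4H-chromen-8-yl]-4-methoxyphenyl}prop-2-en-1-one | CCOc1cc(OC)c(-c2cc(OC)ccc2/C=C/C(=O)c2c(O)cc(OCc3ccccc3)cc2OCc2ccccc2)c2oc(-c3ccc(OC)cc3)cc(=O)c12 | intermediate
27 | 8-{2-[5,7-bis(benzyloxy)-4-oxochroman-2-yl]-5-methoxyphenyl}-5-ethoxy-7-methoxy-2-(4-methoxyphenyl)-4H-chromen-4-one (racemic flavanone, transient) | CCOc1cc(OC)c(-c2cc(OC)ccc2C2CC(=O)c3c(OCc4ccccc4)cc(OCc4ccccc4)cc3O2)c2oc(-c3ccc(OC)cc3)cc(=O)c12 | intermediate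
28 | 8-{2-[5,7-bis(benzyloxy)-4-oxo-4H-chromen-2-yl]-5-methoxyphenyl}-5-ethoxy-7-methoxy-2-(4-methoxyphenyl)-4H-chromen-4-one | CCOc1cc(OC)c(-c2cc(OC)ccc2-c2cc(=O)c3c(OCc4ccccc4)cc(OCc4ccccc4)cc3o2)c2oc(-c3ccc(OC)cc3)cc(=O)c12 | intermediate
29 | 8-[2-(5,7-dihydroxy-4-oxo-4H-chromen-2-yl)-5-methoxyphenyl]-5-hydroxy-7-methoxy-2-(4-methoxyphenyl)-4H-chromen-4-one | COc1ccc(-c2cc(=O)c3c(O)cc(OC)c(-c4cc(OC)ccc4-c4cc(=O)c5c(O)cc(O)cc5o4)c3o2)cc1 | target

Total step count: 12. Longest linear sequence: 10 steps (1, 2, 4, 5, 6, 7, 8, 10, 11, 12).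

Steps most likely to fail

Step 4. The donor-stabilised cyclobutenone may open too slowly. Ketene dimerisation, thermal decay of the ynol ether or sluggish capture at the hindered aryl-bearing alkyne carbon could then outrun the cascade.

The fallback sets out from 2 and comes back at 22; it makes the biaryl bond by cross-coupling onto a ready-made ring A. Miyaura borylation of 2 (B2pin2, PdCl2(dppf), KOAc, dioxane, 90 °C) gives 2-[2-(1,3-dioxolan-2-yl)-5-methoxyphenyl]-4,4,5,5-tetramethyl-1,3,2-dioxaborolane F1. Commercial 5-hydroxy-7,4'-dimethoxyflavone is ethylated at the chelated hydroxyl (EtI, K2CO3, DMF, 60 °C) to 5-ethoxy-7-methoxy-2-(4-methoxyphenyl)-4H-chromen-4-one F2. Electrophilic iodination (I2, CF3CO2Ag, CH2Cl2), which in 5,7-dialkoxyflavones goes to C8, gives 5-ethoxy-8-iodo-7-methoxy-2-(4-methoxyphenyl)-4H-chromen-4-one F3. Suzuki–Miyaura coupling of F1 and F3 (Pd(OAc)2, SPhos, K3PO4, toluene–water, 90 °C) gives 22, which the acid half of step 8 converts into 23. Steps 2 to 7 then fall away.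

Step 10. Condensation at the hindered, para-methoxy-deactivated aldehyde may be slow enough for hydroxide to attack C2 of the finished pyranone of unit 1 and open it.

The fallback sets out from 23 and comes back at 28; it builds unit 2 by acyl transfer in place of an aldol condensation. Pinnick oxidation of 23 (NaClO2, NaH2PO4, 2-methylbut-2-ene, t-BuOH–water) gives 2-[5-ethoxy-7-methoxy-2-(4-methoxyphenyl)-4-oxo-4H-chromen-8-yl]-4-methoxybenzoic acid F4. Esterification with phenol 25 (EDC·HCl, DMAP, CH2Cl2) gives 2-acetyl-3,5-bis(benzyloxy)phenyl 2-[5-ethoxy-7-methoxy-2-(4-methoxyphenyl)-4-oxo-4H-chromen-8-yl]-4-methoxybenzoate F5. Baker–Venkataraman rearrangement with a non-nucleophilic base (LiN(SiMe3)2, THF, −78 °C to rt) gives 1-[2,4-bis(benzyloxy)-6-hydroxyphenyl]-3-{2-[5-ethoxy-7-methoxy-2-(4-methoxyphenyl)-4-oxo-4H-chromen-8-yl]-4-methoxyphenyl}propane-1,3-dione F6. Cyclodehydration (p-TsOH, toluene, reflux) then gives 28.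

Step 2. The cross-coupling may stall because the zinc acetylide carries amine and alkoxide from its generation and the bromide is ortho-substituted. The ynol ether may also be hydrated during isolation.

The fallback sets out from 2 and comes back at 6; it makes the triple bond by elimination on the arene rather than by coupling. Bromine–lithium exchange of 2 (n-BuLi, THF, −78 °C) gives [2-(1,3-dioxolan-2-yl)-5-methoxyphenyl]lithium F7. This is acylated with N,2-dimethoxy-N-methylacetamide to 1-[2-(1,3-dioxolan-2-yl)-5-methoxyphenyl]-2-methoxyethan-1-one F8. The chelated enolate (LiN(SiMe3)2, THF–DMPU, −78 °C) is trapped with PhNTf2 as (Z)-1-[2-(1,3-dioxolan-2-yl)-5-methoxyphenyl]-2-methoxyvinyl trifluoromethanesulfonate F9. Anti elimination with KOtBu (−78 °C to rt) gives 6.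

Further compounds
F1 | step 4 | 2-[2-(1,3-dioxolan-2-yl)-5-methoxyphenyl]-4,4,5,5-tetramethyl-1,3,2-dioxaborolane | COc1ccc(C2OCCO2)c(B2OC(C)(C)C(C)(C)O2)c1
F2 | step 4 | 5-ethoxy-7-methoxy-2-(4-methoxyphenyl)-4H-chromen-4-one | CCOc1cc(OC)cc2oc(-c3ccc(OC)cc3)cc(=O)c12
F3 | step 4 | 5-ethoxy-8-iodo-7-methoxy-2-(4-methoxyphenyl)-4H-chromen-4-one | CCOc1cc(OC)c(I)c2oc(-c3ccc(OC)cc3)cc(=O)c12
F4 | step 10 | 2-[5-ethoxy-7-methoxy-2-(4-methoxyphenyl)-4-oxo-4H-chromen-8-yl]-4-methoxybenzoic acid | CCOc1cc(OC)c(-c2cc(OC)ccc2C(=O)O)c2oc(-c3ccc(OC)cc3)cc(=O)c12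
F5 | step 10 | 2-acetyl-3,5-bis(benzyloxy)phenyl 2-[5-ethoxy-7-methoxy-2-(4-methoxyphenyl)-4-oxo-4H-chromen-8-yl]-4-methoxybenzoate | CCOc1cc(OC)c(-c2cc(OC)ccc2C(=O)Oc2cc(OCc3ccccc3)cc(OCc3ccccc3)c2C(C)=O)c2oc(-c3ccc(OC)cc3)cc(=O)c12
F6 | step 10 | 1-[2,4-bis(benzyloxy)-6-hydroxyphenyl]-3-{2-[5-ethoxy-7-methoxy-2-(4-methoxyphenyl)-4-oxo-4H-chromen-8-yl]-4-methoxyphenyl}propane-1,3-dione | CCOc1cc(OC)c(-c2cc(OC)ccc2C(=O)CC(=O)c2c(O)cc(OCc3ccccc3)cc2OCc2ccccc2)c2oc(-c3ccc(OC)cc3)cc(=O)c12
F7 | step 2 | [2-(1,3-dioxolan-2-yl)-5-methoxyphenyl]lithium | [Li]c1cc(OC)ccc1C1OCCO1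
F8 | step 2 | 1-[2-(1,3-dioxolan-2-yl)-5-methoxyphenyl]-2-methoxyethan-1-one | COCC(=O)c1cc(OC)ccc1C1OCCO1
F9 | step 2 | (Z)-1-[2-(1,3-dioxolan-2-yl)-5-methoxyphenyl]-2-methoxyvinyl trifluoromethanesulfonate | CO/C=C(\OS(=O)(=O)C(F)(F)F)c1cc(OC)ccc1C1OCCO1
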